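**Retrosynthetic overview**
- Feature: the depside oxygen is bound to C4 of ring B, whose neighbours C3 and C5 carry only hydrogen. The acyl carbon hangs on C1 of ring A, between the C2 heptyl chain and the C6 oxygen. The ester is therefore cut at the O–C4(aryl) bond, not at the acyl–O bond.
- O–C4 bond: oxidative copper coupling of the ring A carboxylic acid (6-OH masked as MOM ether) with a ring B C4 boronic acid (acid masked as tert-butyl ester).
- C4–B bond: sterically governed iridium C–H borylation of the 1,2,3-trisubstituted ring B ester. Each heptyl chain comes from an aryl CH3 plus hexyl iodide by lateral lithiation of an ortho-toluate.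
- No ring is formed, since both benzene rings are bought. One acid treatment at the end frees the phenol and the acid.

Key step: step 8

Remark on the chemistry: the target has no stereocentre. Binding of a carboxylic acid to Cu(OTf)2 releases triflic acid and both masks are acid-labile, so the coupling is run with 2,6-lutidine as proton sink. Lithium diisopropylamide is taken as the commercial solution.

**Step 1**
Reactants: 1 methyl 2-hydroxy-4-methoxy-6-methylbenzoate
Product: 3 methyl 4-methoxy-2-(methoxymethoxy)-6-methylbenzoate, via sodium phenolate 2 (not isolated)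
Conditions: NaH (1.3 equiv), DMF, 0 °C; then MOMCl (1.4 equiv), 0 °C → rt
Reagents that add atoms: chloromethyl methyl ether (MOMCl), COCCl; sodium hydride, [Na+].[H-] (its sodium stays only in 2)
Why: Williamson-type O-alkylation: irreversible deprotonation by NaH breaks the hydrogen bond between the C2 hydroxyl and the ester carbonyl, and the free phenolate 2 should displace chloride from the very reactive chloromethyl ether.

**Step 2**
Reactants: 3 methyl 4-methoxy-2-(methoxymethoxy)-6-methylbenzoate; 4 1-iodohexane
Product: 6 methyl 2-heptyl-4-methoxy-6-(methoxymethoxy)benzoate, via benzylic lithium species 5 (not isolated)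
Conditions: LiN(iPr)2 (1.15 equiv), THF, −78 °C; then 4 (1.4 equiv), −78 → −30 °C; aq. NH4Cl
Reagents that add atoms: 1-iodohexane (4), CCCCCCI; lithium diisopropylamide, CC(C)[N-]C(C)C.[Li+] (its lithium stays only in 5)
Why: Lateral lithiation of an ortho-toluate followed by SN2 alkylation: the C6 methyl protons are acidified by conjugation with the ester, the amide base removes one of them at −78 °C without touching the ring C–H bonds, the ester carbonyl between two ortho substituents is shielded against self-condensation, and the primary iodide should add the six missing carbons of the heptyl chain.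

**Step 3**
Reactants: 6 methyl 2-heptyl-4-methoxy-6-(methoxymethoxy)benzoate
Product: 8 2-heptyl-4-methoxy-6-(methoxymethoxy)benzoic acid, via potassium carboxylate 7 (not isolated)
Conditions: KOH (10 equiv), DMSO–H2O 4:1, 100 °C; then cold 1 M HCl to pH 4, 0 °C, immediate extraction (EtOAc)
Reagents that add atoms: potassium hydroxide, [K+].[OH-] (oxygen stays in 8, potassium only in 7)
Why: Saponification by acyl–oxygen cleavage: poorly solvated hydroxide in hot aqueous DMSO should reach the doubly ortho-flanked ester carbonyl, the acetal and the aryl methyl ether are inert to base, and a short cold acidification to pH 4 should protonate carboxylate 7 without opening the acetal.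

**Step 4**
Reactants: 9 2-methoxy-6-methylbenzoic acid
Product: 10 tert-butyl 2-methoxy-6-methylbenzoate
Conditions: tert-butyl 2,2,2-trichloroacetimidate (2 equiv), BF3·OEt2 (cat.), CH2Cl2–cyclohexane, rt
Reagents that add atoms: tert-butyl 2,2,2-trichloroacetimidate, CC(C)(C)OC(=N)C(Cl)(Cl)Cl
Why: Trichloroacetimidate tert-butylation: the tert-butyl group is handed to the carboxylate oxygen as a cation equivalent, so the crowded acyl carbon is never attacked and the ortho substituents should not slow the esterification.

**Step 5**
Reactants: 10 tert-butyl 2-methoxy-6-methylbenzoate; 4 1-iodohexane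
Product: 12 tert-butyl 2-heptyl-6-methoxybenzoate, via benzylic lithium species 11 (not isolated)
Conditions: LiN(iPr)2 (1.15 equiv), THF, −78 °C; then 4 (1.4 equiv), −78 → −20 °C; aq. NH4Cl
Reagents that add atoms: 1-iodohexane (4), CCCCCCI; lithium diisopropylamide, CC(C)[N-]C(C)C.[Li+] (its lithium stays only in 11)
Why: Lateral lithiation and SN2 alkylation as in step 2, here made cleaner by the tert-butyl ester, whose bulk should suppress attack of the benzylic anion 11 on a second ester.

**Step 6**
Reactants: 12 tert-butyl 2-heptyl-6-methoxybenzoate; 13 bis(pinacolato)diboron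
Product: 14 tert-butyl 2-heptyl-6-methoxy-4-(4,4,5,5-tetramethyl-1,3,2-dioxaborolan-2-yl)benzoate
Conditions: [Ir(OMe)(cod)]2 (1.5 mol %), 4,4'-di-tert-butyl-2,2'-bipyridine (3 mol %), 13 (1.0 equiv), THF, 80 °C (sealed vessel)
Reagents that add atoms: bis(pinacolato)diboron (13), CC1(C)OB(OC1(C)C)B1OC(C)(C)C(C)(C)O1
Why: Iridium-catalysed aromatic C–H borylation (Hartwig–Miyaura borylation): the crowded trivalent iridium tris(boryl) catalyst avoids C–H bonds next to a substituent, so of C3–H (beside heptyl), C5–H (beside methoxy) and C4–H only the last should react, and a second borylation has no open site.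

**Step 7**
Reactants: 14 tert-butyl 2-heptyl-6-methoxy-4-(4,4,5,5-tetramethyl-1,3,2-dioxaborolan-2-yl)benzoate
Product: 15 [4-(tert-butoxycarbonyl)-3-heptyl-5-methoxyphenyl]boronic acid
Conditions: NaIO4 (3 equiv), NH4OAc (3 equiv), acetone–H2O 1:1, rt
Reagents that add atoms: water, O
Why: Oxidative deprotection of a pinacol boronate: periodate cleaves the pinacol that hydrolysis releases (Malaprade glycol cleavage) and so pulls the equilibrium to the boronic acid, while the ammonium acetate buffer keeps the medium near neutral for the tert-butyl ester.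

**Step 8**
Reactants: 8 2-heptyl-4-methoxy-6-(methoxymethoxy)benzoic acid; 15 [4-(tert-butoxycarbonyl)-3-heptyl-5-methoxyphenyl]boronic acid
Product: 16 tert-butyl 2-heptyl-4-[2-heptyl-4-methoxy-6-(methoxymethoxy)benzoyloxy]-6-methoxybenzoate
Conditions: 8 (1.0 equiv), 15 (1.5 equiv), Cu(OTf)2 (40 mol %), urea (1 equiv), 2,6-lutidine (1 equiv), 4 Å molecular sieves, EtOAc, dry air, 60 °C
Reagents that add atoms: none
Why: The carboxylate of 8 replaces triflate on divalent copper, boronic acid 15 hands its aryl group to this copper carboxylate, oxidation lifts the aryl copper carboxylate to trivalent copper, and C–O reductive elimination should release aryl ester 16 while air returns monovalent copper to the divalent state. This is the Chan–Lam oxidative coupling in its carboxylic acid/arylboronic acid form, which is established for benzoic acids with Cu(OTf)2, urea and air. No ring is closed and no stereocentre is created. The new bond starts at the carboxylate oxygen, one atom out from the acyl carbon that heptyl and the acetal oxygen crowd, and ends at C4 of ring B, whose neighbours C3 and C5 bear hydrogen, so transmetalation and reductive elimination meet no ortho substituent on the aryl side. Chemoselectivity for the carboxylate oxygen is secured by the MOM ether, which removes the phenol as a second oxygen nucleophile, by triflate, which unlike acetate does not itself couple, and by the sieves, which limit water as a competitor. 2,6-Lutidine takes up the triflic acid freed on carboxylate binding, so that the acetal of ring A and the tert-butyl ester of ring B should survive.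

**Step 9**
Reactants: 16 tert-butyl 2-heptyl-4-[2-heptyl-4-methoxy-6-(methoxymethoxy)benzoyloxy]-6-methoxybenzoate
Product: 17 2-heptyl-4-[(2-heptyl-6-hydroxy-4-methoxybenzoyl)oxy]-6-methoxybenzoic acid (target)
Conditions: CF3CO2H–CH2Cl2–H2O 10:10:1, 0 °C → rt
Reagents that add atoms: none
Why: Acidolysis of both masks in one operation: trifluoroacetic acid ionises the tert-butyl ester by alkyl–oxygen cleavage and opens the acetal through its oxocarbenium ion, which water intercepts, whereas the aryl ester with its shielded acyl carbon and the two aryl methyl ethers should be inert at or below room temperature.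

**Compound list**
1 | methyl 2-hydroxy-4-methoxy-6-methylbenzoate | COc1cc(C)c(C(=O)OC)c(O)c1 | starting material
2 | sodium 3-methoxy-2'-ester phenolate of 1 (sodium 5-methoxy-2-(methoxycarbonyl)-3-methylphenolate) | [Na+].[O-]c1cc(OC)cc(C)c1C(=O)OC | intermediate
3 | methyl 4-methoxy-2-(methoxymethoxy)-6-methylbenzoate | COCOc1cc(OC)cc(C)c1C(=O)OC | intermediate
4 | 1-iodohexane | CCCCCCI | starting material
5 | benzylic lithium species of 3 (methyl 2-(lithiomethyl)-4-methoxy-6-(methoxymethoxy)benzoate) | [Li]Cc1cc(OC)cc(OCOC)c1C(=O)OC | intermediate
6 | methyl 2-heptyl-4-methoxy-6-(methoxymethoxy)benzoate | CCCCCCCc1cc(OC)cc(OCOC)c1C(=O)OC | intermediate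
7 | potassium 2-heptyl-4-methoxy-6-(methoxymethoxy)benzoate | CCCCCCCc1cc(OC)cc(OCOC)c1C(=O)[O-].[K+] | intermediate
8 | 2-heptyl-4-methoxy-6-(methoxymethoxy)benzoic acid | CCCCCCCc1cc(OC)cc(OCOC)c1C(=O)O | intermediate
9 | 2-methoxy-6-methylbenzoic acid | COc1cccc(C)c1C(=O)O | starting material
10 | tert-butyl 2-methoxy-6-methylbenzoate | COc1cccc(C)c1C(=O)OC(C)(C)C | intermediate
11 | benzylic lithium species of 10 (tert-butyl 2-(lithiomethyl)-6-methoxybenzoate) | [Li]Cc1cccc(OC)c1C(=O)OC(C)(C)C | intermediate
12 | tert-butyl 2-heptyl-6-methoxybenzoate | CCCCCCCc1cccc(OC)c1C(=O)OC(C)(C)C | intermediate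
13 | bis(pinacolato)diboron | CC1(C)OB(OC1(C)C)B1OC(C)(C)C(C)(C)O1 | starting material
14 | tert-butyl 2-heptyl-6-methoxy-4-(4,4,5,5-tetramethyl-1,3,2-dioxaborolan-2-yl)benzoate | CCCCCCCc1cc(B2OC(C)(C)C(C)(C)O2)cc(OC)c1C(=O)OC(C)(C)C | intermediate
15 | [4-(tert-butoxycarbonyl)-3-heptyl-5-methoxyphenyl]boronic acid | CCCCCCCc1cc(B(O)O)cc(OC)c1C(=O)OC(C)(C)C | intermediate
16 | tert-butyl 2-heptyl-4-[2-heptyl-4-methoxy-6-(methoxymethoxy)benzoyloxy]-6-methoxybenzoate | CCCCCCCc1cc(OC)cc(OCOC)c1C(=O)Oc1cc(CCCCCCC)c(C(=O)OC(C)(C)C)c(OC)c1 | intermediate
17 | 2-heptyl-4-[(2-heptyl-6-hydroxy-4-methoxybenzoyl)oxy]-6-methoxybenzoic acid | CCCCCCCc1cc(OC)cc(O)c1C(=O)Oc1cc(CCCCCCC)c(C(=O)O)c(OC)c1 | target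

**Step count**
Total step count: 9 (ring A arm steps 1–3, ring B arm steps 4–7, then steps 8 and 9).
Longest linear sequence: 6 steps (steps 4, 5, 6, 7, 8, 9, starting from compound 9).

**Steps most likely to fail**

1. Step 8.
   - Risk: the bulky carboxylate may bind copper and turn it over slowly. Protodeboronation, oxidative hydroxylation and homocoupling of the boronic acid, or acid-induced loss of the acetal and the tert-butyl group, could then outrun C–O bond formation.
   - Fallback, from 15 and 8, back at 16: the boron at C4 is exchanged for oxygen first and the ester is then closed at the acyl–oxygen bond.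
   - ipso-Oxidation of 15 with 30 % H2O2 in THF at 0 °C → rt should give tert-butyl 2-heptyl-4-hydroxy-6-methoxybenzoate F1.
   - Acid 8 is activated with dicyclohexylcarbodiimide in toluene–CH2Cl2 as the O-acylisourea of 8 F2. With catalytic 4-(dimethylamino)pyridine, F2 should acylate the unhindered phenol F1 (Steglich esterification) to give 16.

2. Step 9.
   - Risk: the oxocarbenium ion released from the acetal may attack the electron-rich ring A at C3 or C5. Long exposure to strong acid may also start decarboxylation of the ring B acid.
   - Fallback, from 16, back at 17: the two masks are removed in separate operations, with the acetal carbon trapped on sulfur.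
   - ZnBr2 and 1-propanethiol in CH2Cl2 at 0 °C (short contact) should give tert-butyl 2-heptyl-4-[(2-heptyl-6-hydroxy-4-methoxybenzoyl)oxy]-6-methoxybenzoate F3.
   - 85 % aqueous H3PO4 in toluene at rt should then cleave the tert-butyl ester of F3 under much milder acidity to give 17.

3. Step 2.
   - Risk: capture of the benzylic anion by the unactivated primary iodide may be slower than its attack on the methyl ester of a second molecule (Claisen-type self-condensation). Proton exchange with the product could also lead to double alkylation.
   - Fallback, from 3, back at 8: the electrophilic ester is removed before the anion is made.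
   - Saponification of 3 (KOH, DMSO–H2O, 100 °C) should give potassium 4-methoxy-2-(methoxymethoxy)-6-methylbenzoate F4. Cold acidification to pH 4 then gives 4-methoxy-2-(methoxymethoxy)-6-methylbenzoic acid F5.
   - LiN(iPr)2 (2.2 equiv) in THF, −78 → 0 °C, should convert F5 into the dilithiated carboxylate–benzyl species F6. Its carboxylate cannot be attacked by carbon nucleophiles.
   - Alkylation of F6 with 4 should give lithium 2-heptyl-4-methoxy-6-(methoxymethoxy)benzoate F7, and cold 1 M HCl to pH 4 delivers 8. Step 3 is then no longer needed.

**Further compounds**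
F1 | step 8 | tert-butyl 2-heptyl-4-hydroxy-6-methoxybenzoate | CCCCCCCc1cc(O)cc(OC)c1C(=O)OC(C)(C)C
F2 | step 8 | O-acylisourea of 8 (N,N'-dicyclohexylcarbamimidic 2-heptyl-4-methoxy-6-(methoxymethoxy)benzoic anhydride) | CCCCCCCc1cc(OC)cc(OCOC)c1C(=O)OC(=NC2CCCCC2)NC2CCCCC2
F3 | step 9 | tert-butyl 2-heptyl-4-[(2-heptyl-6-hydroxy-4-methoxybenzoyl)oxy]-6-methoxybenzoate | CCCCCCCc1cc(OC)cc(O)c1C(=O)Oc1cc(CCCCCCC)c(C(=O)OC(C)(C)C)c(OC)c1
F4 | step 2 | potassium 4-methoxy-2-(methoxymethoxy)-6-methylbenzoate | COCOc1cc(OC)cc(C)c1C(=O)[O-].[K+]
F5 | step 2 | 4-methoxy-2-(methoxymethoxy)-6-methylbenzoic acid | COCOc1cc(OC)cc(C)c1C(=O)O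
F6 | step 2 | dilithiated carboxylate–benzyl species (lithium 2-(lithiomethyl)-4-methoxy-6-(methoxymethoxy)benzoate) | [Li]Cc1cc(OC)cc(OCOC)c1C(=O)O[Li]
F7 | step 2 | lithium 2-heptyl-4-methoxy-6-(methoxymethoxy)benzoate | CCCCCCCc1cc(OC)cc(OCOC)c1C(=O)[O-].[Li+]
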